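## Retrosynthetic overview

1. The only ring to build is the γ-lactone. It is made first, by enantioselective oxygen insertion (ring C–O bond) into prochiral cyclobutanone acid 1 through Criegee adduct 2, giving (R)-paraconic acid 3 and fixing C4 of the target.
2. C3–CH2Ar bond: benzylic alcohol 4 is turned into bromide 5, which alkylates dianion 6 (from 3) anti to the carboxylate to give trans acid 7, setting C3.
3. Aryl–C(=O) bond: acid 7 and arylboronic acid 8 are joined through mixed anhydride 9 to give protected ketone 10 (acyl Suzuki coupling).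
4. Last disconnection: the two phenol O-benzyl groups of 10 are removed to give target 11.

Assumption: 1, 4, 8 and mCPBA are bought; L* is the C2-symmetric N,N'-dioxide ligand made of two pipecolic acid N-oxide 2,6-diisopropylanilide units joined N-to-N by a (CH2)3 chain, and whichever antipode delivers the drawn enantiomer in step 1 is used.

## Route

Step 1
Reactants: 1 3-oxocyclobutane-1-carboxylic acid
Product: 3 (R)-paraconic acid [(3R)-5-oxooxolane-3-carboxylic acid], via Criegee adduct 2 (not isolated)
Conditions: mCPBA (1.2 equiv), Sc(OTf)3 (5 mol%), L* (5.5 mol%; the enantiomer that gives (R)-3), EtOAc, −20 °C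
Reagents that add atoms: mCPBA (3-chloroperoxybenzoic acid), OOC(=O)c1cccc(Cl)c1
Why: Proposed new method: a desymmetrising Baeyer–Villiger oxidation of a 3-carboxycyclobutanone, in which the peracid adds to the strained ketone and, in Criegee adduct 2, the substrate's own carboxyl and the hemiketal oxygen bind the chiral trivalent-scandium centre as a cis-1,3 chelate while the perester carbonyl hydrogen-bonds to a ligand anilide N–H, so that only one of the two enantiotopic ring CH2 groups can lie antiperiplanar to the O–O bond and migrates, which forms the lactone C–O bond and sets the (R) centre; the closest known reaction type is the scandium/N,N'-dioxide-catalysed asymmetric Baeyer–Villiger desymmetrisation of 3-aryl- and 3-alkylcyclobutanones, which has not been shown for a free carboxylic acid substituent used as a binding handle.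

Step 2
Reactants: 4 4-benzyloxy-3-methoxybenzyl alcohol
Product: 5 4-benzyloxy-3-methoxybenzyl bromide
Conditions: PBr3 (0.4 equiv), Et2O, 0 °C
Reagents that add atoms: phosphorus tribromide, BrP(Br)Br
Why: Bromination of an electron-rich benzylic alcohol with PBr3 (displacement of the bromophosphite ester by bromide); no stereocentre is involved.

Step 3
Reactants: 3 (R)-paraconic acid; 5 4-benzyloxy-3-methoxybenzyl bromide
Product: 7 (3R,4R)-4-[(4-benzyloxy-3-methoxyphenyl)methyl]-5-oxooxolane-3-carboxylic acid, via dianion 6 (not isolated)
Conditions: NaN(SiMe3)2 (2.2 equiv), THF/DMPU, −78 °C; then 5 (1.05 equiv), −78 → −40 °C; 1 M HCl work-up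
Reagents that add atoms: none
Why: Carboxylate-protected dianion alkylation: the second equivalent of base deprotonates only the lactone α-CH2 (the C–H next to the carboxylate is not acidic, so the existing centre is kept), and the enolate is benzylated on the face anti to the neighbouring carboxylate, which sets the new centre trans (substrate-controlled enolate alkylation, as in α-methylation of paraconic acids).

Step 4
Reactants: 7 (3R,4R)-4-[(4-benzyloxy-3-methoxyphenyl)methyl]-5-oxooxolane-3-carboxylic acid; 8 4-benzyloxy-3-methoxyphenylboronic acid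
Product: 10 (3R,4R)-4-(4-benzyloxy-3-methoxybenzoyl)-3-(4-benzyloxy-3-methoxybenzyl)dihydrofuran-2(3H)-one, via mixed anhydride 9 (not isolated)
Conditions: (tBuCO)2O (1.5 equiv), Pd(OAc)2 (3 mol%), P(4-MeOC6H4)3 (7 mol%), THF, H2O (2.5 equiv), 60 °C
Reagents that add atoms: none
Why: Acyl Suzuki–Miyaura ketone synthesis: zerovalent palladium inserts into the less hindered acyl C–O bond of mixed anhydride 9, the electron-rich arylboronic acid transmetalates and reductive elimination gives the aryl ketone without added base, so lactone, benzyl ethers and the C3 centre are untouched and the ketone-bearing C4 stays in (or relaxes to) the thermodynamically preferred trans arrangement.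

Step 5
Reactants: 10 (3R,4R)-4-(4-benzyloxy-3-methoxybenzoyl)-3-(4-benzyloxy-3-methoxybenzyl)dihydrofuran-2(3H)-one
Product: 11 (3R,4R)-4-(4-hydroxy-3-methoxybenzoyl)-3-(4-hydroxy-3-methoxybenzyl)dihydrofuran-2(3H)-one (target)
Conditions: H2 (1 atm), 10% Pd/C, EtOAc, rt, stopped after 2 equiv H2
Reagents that add atoms: none
Why: Hydrogenolysis of the two aryl benzyl ethers over palladium on carbon; in neutral solvent at 1 atm the 4-oxygenated aryl ketone (vinylogous ester) and the lactone are reduced far more slowly, and no stereocentre is touched.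

## Compound list

1 | 3-oxocyclobutane-1-carboxylic acid | O=C1CC(C(=O)O)C1 | starting material
2 | Criegee adduct, 3-hydroxy-3-[(3-chlorobenzoyl)peroxy]cyclobutane-1-carboxylic acid, hydroxyl cis to carboxyl (scandium-bound) | O[C@]1(OOC(=O)c2cccc(Cl)c2)C[C@H](C(=O)O)C1 | intermediate
3 | (R)-paraconic acid, (3R)-5-oxooxolane-3-carboxylic acid | OC(=O)[C@H]1COC(=O)C1 | intermediate
4 | 4-benzyloxy-3-methoxybenzyl alcohol | COc1cc(CO)ccc1OCc1ccccc1 | starting material
5 | 4-benzyloxy-3-methoxybenzyl bromide | COc1cc(CBr)ccc1OCc1ccccc1 | intermediate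
6 | dianion, disodium (3R)-5-oxido-2,3-dihydrofuran-3-carboxylate | [Na+].[Na+].[O-]C(=O)[C@H]1COC([O-])=C1 | intermediate
7 | (3R,4R)-4-[(4-benzyloxy-3-methoxyphenyl)methyl]-5-oxooxolane-3-carboxylic acid | COc1cc(C[C@H]2C(=O)OC[C@@H]2C(=O)O)ccc1OCc1ccccc1 | intermediate
8 | 4-benzyloxy-3-methoxyphenylboronic acid | COc1cc(B(O)O)ccc1OCc1ccccc1 | starting material
9 | mixed anhydride of 7 with pivalic acid | COc1cc(C[C@H]2C(=O)OC[C@@H]2C(=O)OC(=O)C(C)(C)C)ccc1OCc1ccccc1 | intermediate
10 | (3R,4R)-4-(4-benzyloxy-3-methoxybenzoyl)-3-(4-benzyloxy-3-methoxybenzyl)dihydrofuran-2(3H)-one | COc1cc(C[C@H]2C(=O)OC[C@@H]2C(=O)c2ccc(OCc3ccccc3)c(OC)c2)ccc1OCc1ccccc1 | intermediate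
11 | (3R,4R)-4-(4-hydroxy-3-methoxybenzoyl)-3-(4-hydroxy-3-methoxybenzyl)dihydrofuran-2(3H)-one | COc1cc(C[C@H]2C(=O)OC[C@@H]2C(=O)c2ccc(O)c(OC)c2)ccc1O | target

## Step count and risks

Total steps: 5. Longest linear sequence: 4 (steps 1, 3, 4, 5; step 2 is a side branch).

The three steps most likely to fail:

**Step 1 (proposed new Baeyer–Villiger desymmetrisation).** The risk is low enantioselectivity, because the carboxyl group is small and may bind scandium unproductively. The fallback uses known chemistry and sets out from 1. An uncatalysed Baeyer–Villiger oxidation (mCPBA, CH2Cl2, rt) gives racemic paraconic acid F1. Classical resolution follows, by crystallising the diastereomeric salt with 1-phenylethylamine of the appropriate handedness from EtOH to give 1-phenylethylammonium (R)-5-oxooxolane-3-carboxylate F2. Which amine enantiomer gives the less soluble salt with the (R)-acid has to be checked by experiment. Acidification (1 M HCl) and extraction free the acid, and the fallback comes back to the route at 3.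

**Step 3 (dianion benzylation).** The risks are a poorly soluble dianion, O-benzylation of the carboxylate and double alkylation. The fallback sets out from 3 and replaces the dianion by the mono-enolate of a protected ester. tert-Butyl 2,2,2-trichloroacetimidate with catalytic BF3·OEt2 (CH2Cl2/cyclohexane, rt) gives tert-butyl (3R)-5-oxooxolane-3-carboxylate F3. Kinetic deprotonation of the lactone α-CH2 with LiN(SiMe3)2 (THF, −78 °C), then bromide 5, gives tert-butyl (3R,4R)-4-[(4-benzyloxy-3-methoxyphenyl)methyl]-5-oxooxolane-3-carboxylate F4. The temperature must stay at −78 °C so the hindered C–H next to the tert-butyl ester is not deprotonated. TFA/CH2Cl2 at 0 °C removes the tert-butyl group, and the fallback comes back at 7.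

**Step 4 (acyl Suzuki coupling through the mixed anhydride).** The risks are slow oxidative addition at the α-branched acyl group and competing decarbonylation. The fallback sets out from 7 and goes through a thioester. EtSH, EDC·HCl and catalytic DMAP (CH2Cl2, 0 °C → rt) give S-ethyl (3R,4R)-4-[(4-benzyloxy-3-methoxyphenyl)methyl]-5-oxooxolane-3-carbothioate F5. Base-free Liebeskind–Srogl coupling with boronic acid 8 (Pd2(dba)3, tri(2-furyl)phosphine, Cu(O2CC4H3S), THF, 50 °C) gives the ketone, and the fallback comes back at 10.

## Further compounds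

F1 | step 1 | racemic paraconic acid (5-oxooxolane-3-carboxylic acid) | O=C1CC(C(=O)O)CO1
F2 | step 1 | 1-phenylethylammonium (R)-5-oxooxolane-3-carboxylate (hand of the amine not drawn) | CC([NH3+])c1ccccc1.[O-]C(=O)[C@H]1COC(=O)C1
F3 | step 3 | tert-butyl (3R)-5-oxooxolane-3-carboxylate | CC(C)(C)OC(=O)[C@H]1COC(=O)C1
F4 | step 3 | tert-butyl (3R,4R)-4-[(4-benzyloxy-3-methoxyphenyl)methyl]-5-oxooxolane-3-carboxylate | COc1cc(C[C@H]2C(=O)OC[C@@H]2C(=O)OC(C)(C)C)ccc1OCc1ccccc1
F5 | step 4 | S-ethyl (3R,4R)-4-[(4-benzyloxy-3-methoxyphenyl)methyl]-5-oxooxolane-3-carbothioate | COc1cc(C[C@H]2C(=O)OC[C@@H]2C(=O)SCC)ccc1OCc1ccccc1
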